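**Strategy.** Everything rests on cutting the C4–C5 bond of the trisubstituted oxirane (germacrane numbering: C4 carries the methyl, C5 the hydrogen) that is fused to the ten-membered carbocycle. Because C5 sits next to the C6 carbinol, it is drawn as an α-silyloxy aldehyde and C4 as a sulfonium ylide carbon. One operation, a benzyne-triggered Corey–Chaykovsky macrocyclisation, forms C4–C5, closes the ten-membered ring and the oxirane, and sets C4 and C5 under Felkin control from C6. Its precursor is an acyclic aldehyde thioether in which the butenolide is still an open Z-configured silyloxy ester and C14 is a methyl group; lactonisation and allylic oxidation complete the target.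

Key step: step 10

Remark on the chemistry: germacrane numbering is used throughout (C1=C10 enal olefin; C4/C5 oxirane; C6 lactone carbinol; C7=C11 butenolide olefin; C8 isovalerate carbinol; C12 lactone carbonyl; C13 acetoxymethyl; C14 formyl; C15 methyl); commercial aqueous 1 is assumed to be dried before use, and 14–17 are carried as epimers at C4 because racemic 13 is used and the ylide erases that centre.

Step 1
Reactants: 1 2,2-dimethoxyacetaldehyde; 2 methyl propiolate
Product: 3 methyl (4R)-4-hydroxy-5,5-dimethoxypent-2-ynoate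
Conditions: Me2Zn, ProPhenol ligand (10 mol%, the antipode that gives the 4R alcohol), Ph3P=O (20 mol%), toluene, 0 °C; aq NH4Cl
Reagents that add atoms: none
Why: Zinc–ProPhenol asymmetric alkynylation (Trost) of the aldehyde with the propiolate should set the C6 carbinol (R) under catalyst control.

Step 2
Reactants: 3 methyl (4R)-4-hydroxy-5,5-dimethoxypent-2-ynoate
Product: 4 methyl (4R)-4-(tert-butyldimethylsilyloxy)-5,5-dimethoxypent-2-ynoate
Conditions: TBSOTf, 2,6-lutidine, CH2Cl2, −78 °C
Reagents that add atoms: tert-butyldimethylsilyl trifluoromethanesulfonate, CC(C)(C)[Si](C)(C)OS(=O)(=O)C(F)(F)F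
Why: Silylation masks the C6 hydroxyl so that the Z-hydroxy ester made in step 3 cannot lactonise before the ring closure.

Step 3
Reactants: 4 methyl (4R)-4-(tert-butyldimethylsilyloxy)-5,5-dimethoxypent-2-ynoate; 5 vinylmagnesium bromide; 6 bromomethyl acetate
Product: 8 methyl (2Z)-2-(acetoxymethyl)-3-[(1R)-1-(tert-butyldimethylsilyloxy)-2,2-dimethoxyethyl]penta-2,4-dienoate, via alkenylcopper adduct 7 (not isolated)
Conditions: 5 (2.1 equiv), CuBr·SMe2 (1.05 equiv), THF, −78 °C; then 4; then 6, DMPU, −78 to −40 °C; aq NH4Cl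
Reagents that add atoms: none
Why: Syn-carbocupration of the ynoate followed by alkylation of the configurationally stable alkenylcopper 7 with retention (tandem conjugate addition–alkylation, three components) should fix the tetrasubstituted C7=C11 olefin with the ester cis to the C6 arm.

Step 4
Reactants: 8 methyl (2Z)-2-(acetoxymethyl)-3-[(1R)-1-(tert-butyldimethylsilyloxy)-2,2-dimethoxyethyl]penta-2,4-dienoate
Product: 9 methyl (2E,4R)-2-(acetoxymethyl)-4-(tert-butyldimethylsilyloxy)-3-formyl-5,5-dimethoxypent-2-enoate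
Conditions: OsO4 (2 mol%), NaIO4, 2,6-lutidine, dioxane–H2O, rt
Reagents that add atoms: osmium tetroxide (catalytic oxygen carrier), O=[Os](=O)(=O)=O; sodium periodate (oxygen source), [Na+].[O-]I(=O)(=O)=O
Why: Lemieux–Johnson cleavage should take the monosubstituted vinyl group and leave the tetrasubstituted, ester-bearing olefin, giving the C8 aldehyde.

Step 5
Reactants: 9 methyl (2E,4R)-2-(acetoxymethyl)-4-(tert-butyldimethylsilyloxy)-3-formyl-5,5-dimethoxypent-2-enoate; 10 tributyl(2-methylallyl)stannane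
Product: 11 methyl (2Z,4S)-2-(acetoxymethyl)-3-[(1R)-1-(tert-butyldimethylsilyloxy)-2,2-dimethoxyethyl]-4-hydroxy-6-methylhepta-2,6-dienoate
Conditions: (S)-BINOL (20 mol%), Ti(OiPr)4 (10 mol%), 4 Å molecular sieves, CH2Cl2, −20 °C; aq NaHCO3
Reagents that add atoms: none
Why: Keck asymmetric allylation, in which the (S)-BINOL–titanium catalyst should deliver the 2-methylallyl group to the Si face of the aldehyde and set C8 as S by reagent control.

Step 6
Reactants: 11 methyl (2Z,4S)-2-(acetoxymethyl)-3-[(1R)-1-(tert-butyldimethylsilyloxy)-2,2-dimethoxyethyl]-4-hydroxy-6-methylhepta-2,6-dienoate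
Product: 12 methyl (2Z,4S)-2-(acetoxymethyl)-3-[(1R)-1-(tert-butyldimethylsilyloxy)-2,2-dimethoxyethyl]-6-methyl-4-(3-methylbutanoyloxy)hepta-2,6-dienoate
Conditions: (iBuCO)2O, DMAP, Et3N, CH2Cl2, 0 °C to rt
Reagents that add atoms: 3-methylbutanoic anhydride, CC(C)CC(=O)OC(=O)CC(C)C
Why: DMAP-catalysed acylation installs the C8 isovalerate on the only free hydroxyl.

Step 7
Reactants: 12 methyl (2Z,4S)-2-(acetoxymethyl)-3-[(1R)-1-(tert-butyldimethylsilyloxy)-2,2-dimethoxyethyl]-6-methyl-4-(3-methylbutanoyloxy)hepta-2,6-dienoate; 13 hex-5-en-2-ol (racemic)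
Product: 14 methyl (2Z,4S,6E)-2-(acetoxymethyl)-3-[(1R)-1-(tert-butyldimethylsilyloxy)-2,2-dimethoxyethyl]-10-hydroxy-6-methyl-4-(3-methylbutanoyloxy)undeca-2,6-dienoate (C10 epimers)
Conditions: second-generation Hoveyda–Grubbs catalyst (10 mol%), 13 (5 equiv), CH2Cl2, 40 °C
Reagents that add atoms: none
Why: Olefin cross-metathesis of the 1,1-disubstituted olefin with an excess of the terminal alkene should give the trisubstituted C1=C10 olefin with the E isomer favoured, and any minor isomer converges at step 12, which resets this geometry.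

Step 8
Reactants: 14 methyl (2Z,4S,6E)-2-(acetoxymethyl)-3-[(1R)-1-(tert-butyldimethylsilyloxy)-2,2-dimethoxyethyl]-10-hydroxy-6-methyl-4-(3-methylbutanoyloxy)undeca-2,6-dienoate
Product: 15 methyl (2Z,4S,6E)-2-(acetoxymethyl)-3-[(1R)-1-(tert-butyldimethylsilyloxy)-2,2-dimethoxyethyl]-6-methyl-4-(3-methylbutanoyloxy)-10-(phenylsulfanyl)undeca-2,6-dienoate (C10 epimers)
Conditions: PhSH, PPh3, DIAD, THF, 0 °C to rt
Reagents that add atoms: thiophenol, Sc1ccccc1
Why: Mitsunobu thioetherification (SN2 at the secondary carbinol) installs the sulfide that later becomes the ylide carbon C4.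

Step 9
Reactants: 15 methyl (2Z,4S,6E)-2-(acetoxymethyl)-3-[(1R)-1-(tert-butyldimethylsilyloxy)-2,2-dimethoxyethyl]-6-methyl-4-(3-methylbutanoyloxy)-10-(phenylsulfanyl)undeca-2,6-dienoate
Product: 16 methyl (2Z,4S,6E)-2-(acetoxymethyl)-3-[(1R)-1-(tert-butyldimethylsilyloxy)-2-oxoethyl]-6-methyl-4-(3-methylbutanoyloxy)-10-(phenylsulfanyl)undeca-2,6-dienoate (C10 epimers)
Conditions: TESOTf, 2,4,6-collidine, CH2Cl2, 0 °C; then H2O
Reagents that add atoms: water, O
Why: Fujioka–Kita acetal cleavage (silyl triflate and a pyridine base, then water) should free the C5 aldehyde without harming the silyl ether, esters or sulfide, and never passes through a free C5 alcohol that would close a δ-lactone on the cis ester.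

Step 10
Reactants: 16 methyl (2Z,4S,6E)-2-(acetoxymethyl)-3-[(1R)-1-(tert-butyldimethylsilyloxy)-2-oxoethyl]-6-methyl-4-(3-methylbutanoyloxy)-10-(phenylsulfanyl)undeca-2,6-dienoate
Product: 20 methyl (4R,5R,6R,8S)-13-acetoxy-6-(tert-butyldimethylsilyloxy)-4,5-epoxy-8-(3-methylbutanoyloxy)germacra-1(10),7(11)-dien-12-oate (C9 and C2 trans at C1=C10), via S-arylated zwitterion 17 (not isolated), via sulfonium ylide 18 (not isolated), via betaine 19 (not isolated)
Conditions: 2-(trimethylsilyl)phenyl triflate (slow addition), CsF, 18-crown-6, THF (0.001 M), 0 °C to rt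
Reagents that add atoms: none
Why: Proposed new method: benzyne, released slowly by fluoride, S-arylates the thioether to zwitterion 17, whose ortho-carbanion removes the only α-hydrogen (C4–H) through a five-membered transition state to give diphenylsulfonium ylide 18; 18 adds to the C5 aldehyde (C4–C5 bond, betaine 19) and the alkoxide then expels Ph2S to close the oxirane. The closest known reactions are aryne-triggered sulfonium ylide formation from alkyl aryl sulfides and the intramolecular Corey–Chaykovsky epoxidation of carbonyl-tethered sulfonium salts in small rings; joining them in a ten-membered closure is the unproven part. The carbocycle closes by 10-exo-trig addition to the aldehyde and the oxirane by 3-exo-tet substitution with inversion at C4, so both C4 epimers of 16 converge. C5 should be set by polar Felkin–Anh attack anti to the C6–OTBS bond (5,6-anti, 5R), and C4 (4R) by the anti betaine in which the C3 ring arm and C6 lie trans across the new bond, the arrangement of trans-4,5-epoxygermacranolides. The step needs sulfur to outrun the olefin and the aldehyde as partners for benzyne, ylide formation without external base so that the enolisable α-silyloxy aldehyde and the esters survive, and ring closure to outrun intermolecular attack; the soft unhindered sulfide, the absence of any second aldehyde (C14 is still a methyl), the nine-membered or larger transition states needed to reach any ester, and 0.001 M dilution should secure these.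

Step 11
Reactants: 20 methyl (4R,5R,6R,8S)-13-acetoxy-6-(tert-butyldimethylsilyloxy)-4,5-epoxy-8-(3-methylbutanoyloxy)germacra-1(10),7(11)-dien-12-oate
Product: 22 (4R,5R,6R,8S)-13-acetoxy-4,5-epoxy-8-(3-methylbutanoyloxy)germacra-1(10),7(11)-dien-12,6-olide (C14 methyl; C9 and C2 trans), via hydroxy ester 21 (not isolated)
Conditions: HF·pyridine, excess pyridine, THF, 0 °C to rt
Reagents that add atoms: none
Why: Fluoride desilylation frees the C6 hydroxyl, which should lactonise at once on the cis methyl ester (5-exo-trig acyl substitution), while the buffered acidic medium avoids Payne migration and transannular opening of the oxirane.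

Step 12
Reactants: 22 (4R,5R,6R,8S)-13-acetoxy-4,5-epoxy-8-(3-methylbutanoyloxy)germacra-1(10),7(11)-dien-12,6-olide
Product: 23 (4R,5R,6R,8S)-13-acetoxy-4,5-epoxy-14-hydroxy-8-(3-methylbutanoyloxy)germacra-1(10),7(11)-dien-12,6-olide (C9 and C2 cis at C1=C10)
Conditions: SeO2 (0.5 equiv), t-BuOOH, CH2Cl2, rt
Reagents that add atoms: selenium dioxide (catalytic oxygen carrier), O=[Se]=O; tert-butyl hydroperoxide (oxygen source), CC(C)(C)OO
Why: Riley allylic oxidation (ene reaction then [2,3]-sigmatropic shift) should hydroxylate the C14 methyl and, as in the known oxidation of 1(10)-trans 4,5-epoxygermacranolides, turn the C1=C10 olefin so that the new CH2OH is trans to C2 and C9 is cis to C2.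

Step 13
Reactants: 23 (4R,5R,6R,8S)-13-acetoxy-4,5-epoxy-14-hydroxy-8-(3-methylbutanoyloxy)germacra-1(10),7(11)-dien-12,6-olide
Product: 24 target, (4R,5R,6R,8S)-13-acetoxy-4,5-epoxy-8-(3-methylbutanoyloxy)-14-oxogermacra-1(10),7(11)-dien-12,6-olide (CNP0289605.1)
Conditions: MnO2, CH2Cl2, rt
Reagents that add atoms: none
Why: MnO2 oxidation of the primary allylic alcohol should give the conjugated aldehyde with retention of olefin geometry and without touching the oxirane, the esters or the lactone.

**Compound list**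

1 | 2,2-dimethoxyacetaldehyde | COC(OC)C=O | starting material
2 | methyl propiolate | C#CC(=O)OC | starting material
3 | methyl (4R)-4-hydroxy-5,5-dimethoxypent-2-ynoate | COC(=O)C#C[C@@H](O)C(OC)OC | intermediate
4 | methyl (4R)-4-(tert-butyldimethylsilyloxy)-5,5-dimethoxypent-2-ynoate | COC(=O)C#C[C@@H](O[Si](C)(C)C(C)(C)C)C(OC)OC | intermediate
5 | vinylmagnesium bromide | C=C[Mg]Br | starting material
6 | bromomethyl acetate | CC(=O)OCBr | starting material
7 | alkenylcopper adduct of 4 (copper on C2, cis to the new vinyl group; present as the vinyl cuprate) | COC(=O)/C([Cu])=C(/C=C)[C@@H](O[Si](C)(C)C(C)(C)C)C(OC)OC | intermediate (not isolated)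
8 | methyl (2Z)-2-(acetoxymethyl)-3-[(1R)-1-(tert-butyldimethylsilyloxy)-2,2-dimethoxyethyl]penta-2,4-dienoate | COC(=O)/C(COC(C)=O)=C(/C=C)[C@@H](O[Si](C)(C)C(C)(C)C)C(OC)OC | intermediate
9 | methyl (2E,4R)-2-(acetoxymethyl)-4-(tert-butyldimethylsilyloxy)-3-formyl-5,5-dimethoxypent-2-enoate | COC(=O)/C(COC(C)=O)=C(/C=O)[C@@H](O[Si](C)(C)C(C)(C)C)C(OC)OC | intermediate
10 | tributyl(2-methylallyl)stannane | CCCC[Sn](CCCC)(CCCC)CC(C)=C | starting material
11 | methyl (2Z,4S)-2-(acetoxymethyl)-3-[(1R)-1-(tert-butyldimethylsilyloxy)-2,2-dimethoxyethyl]-4-hydroxy-6-methylhepta-2,6-dienoate | COC(=O)/C(COC(C)=O)=C(/[C@@H](O)CC(C)=C)[C@@H](O[Si](C)(C)C(C)(C)C)C(OC)OC | intermediate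
12 | methyl (2Z,4S)-2-(acetoxymethyl)-3-[(1R)-1-(tert-butyldimethylsilyloxy)-2,2-dimethoxyethyl]-6-methyl-4-(3-methylbutanoyloxy)hepta-2,6-dienoate | COC(=O)/C(COC(C)=O)=C(/[C@@H](OC(=O)CC(C)C)CC(C)=C)[C@@H](O[Si](C)(C)C(C)(C)C)C(OC)OC | intermediate
13 | hex-5-en-2-ol (racemic) | CC(O)CCC=C | starting material
14 | methyl (2Z,4S,6E)-2-(acetoxymethyl)-3-[(1R)-1-(tert-butyldimethylsilyloxy)-2,2-dimethoxyethyl]-10-hydroxy-6-methyl-4-(3-methylbutanoyloxy)undeca-2,6-dienoate, C10 epimers | COC(=O)/C(COC(C)=O)=C(/[C@@H](OC(=O)CC(C)C)C/C(C)=C/CCC(C)O)[C@@H](O[Si](C)(C)C(C)(C)C)C(OC)OC | intermediate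
15 | the 10-(phenylsulfanyl) analogue of 14, C10 epimers | COC(=O)/C(COC(C)=O)=C(/[C@@H](OC(=O)CC(C)C)C/C(C)=C/CCC(C)Sc1ccccc1)[C@@H](O[Si](C)(C)C(C)(C)C)C(OC)OC | intermediate
16 | methyl (2Z,4S,6E)-2-(acetoxymethyl)-3-[(1R)-1-(tert-butyldimethylsilyloxy)-2-oxoethyl]-6-methyl-4-(3-methylbutanoyloxy)-10-(phenylsulfanyl)undeca-2,6-dienoate, C10 epimers | COC(=O)/C(COC(C)=O)=C(/[C@@H](OC(=O)CC(C)C)C/C(C)=C/CCC(C)Sc1ccccc1)[C@@H](O[Si](C)(C)C(C)(C)C)C=O | intermediate
17 | S-arylated zwitterion of 16 (diphenylsulfonium with an ortho aryl anion) | COC(=O)/C(COC(C)=O)=C(/[C@@H](OC(=O)CC(C)C)C/C(C)=C/CCC(C)[S+](c1ccccc1)c1cccc[c-]1)[C@@H](O[Si](C)(C)C(C)(C)C)C=O | intermediate (not isolated)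
18 | diphenylsulfonium ylide (carbanion at germacrane C4) | COC(=O)/C(COC(C)=O)=C(/[C@@H](OC(=O)CC(C)C)C/C(C)=C/CC[C-](C)[S+](c1ccccc1)c1ccccc1)[C@@H](O[Si](C)(C)C(C)(C)C)C=O | intermediate (not isolated)
19 | ten-membered betaine (C5 alkoxide, C4 diphenylsulfonium) | COC(=O)/C(COC(C)=O)=C1/[C@@H](OC(=O)CC(C)C)C/C(C)=C/CC[C@](C)([S+](c2ccccc2)c2ccccc2)[C@H]([O-])[C@@H]1O[Si](C)(C)C(C)(C)C | intermediate (not isolated)
20 | methyl (4R,5R,6R,8S)-13-acetoxy-6-(tert-butyldimethylsilyloxy)-4,5-epoxy-8-(3-methylbutanoyloxy)germacra-1(10),7(11)-dien-12-oate, C9/C2 trans at C1=C10, ester cis to C6 | COC(=O)/C(COC(C)=O)=C1/[C@@H](OC(=O)CC(C)C)C/C(C)=C/CC[C@@]2(C)O[C@@H]2[C@@H]1O[Si](C)(C)C(C)(C)C | intermediate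
21 | 6-hydroxy ester from 20 | COC(=O)/C(COC(C)=O)=C1/[C@@H](OC(=O)CC(C)C)C/C(C)=C/CC[C@@]2(C)O[C@@H]2[C@@H]1O | intermediate (not isolated)
22 | (4R,5R,6R,8S)-13-acetoxy-4,5-epoxy-8-(3-methylbutanoyloxy)germacra-1(10),7(11)-dien-12,6-olide, C14 methyl, C9/C2 trans | CC(=O)OCC1=C2[C@@H](OC(=O)CC(C)C)C/C(C)=C/CC[C@@]3(C)O[C@@H]3[C@@H]2OC1=O | intermediate
23 | 14-hydroxy analogue of 22 with C9/C2 cis at C1=C10 | CC(=O)OCC1=C2[C@@H](OC(=O)CC(C)C)C/C(CO)=C\CC[C@@]3(C)O[C@@H]3[C@@H]2OC1=O | intermediate
24 | CNP0289605.1 | CC(=O)OCC1=C2[C@@H](OC(=O)CC(C)C)C/C(C=O)=C\CC[C@@]3(C)O[C@@H]3[C@@H]2OC1=O | target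

**Totals and risks**

Total step count: 13. Longest linear sequence: 13 steps (1 to 24); all coupling partners are commercial.

Steps most likely to fail:

1. Step 10 (Proposed new method). The S-arylated zwitterion may lose Ph2S by β-elimination instead of forming the ylide, the ylide may decompose before the slow ten-membered closure, or the cis/trans selectivity at C4 may be poor. The fallback uses known chemistry and makes the oxirane first, then closes the ring at C1=C10. It sets out from 12. Acetal cleavage under the conditions of step 9 gives the aldehyde F1. Diphenyl(hex-5-en-2-yl)sulfonium tetrafluoroborate F2 is made from ethyldiphenylsulfonium tetrafluoroborate with LDA and then 4-iodobut-1-ene. F2 is deprotonated with LDA at −78 °C and the preformed ylide is added to F1 (intermolecular Corey–Chaykovsky epoxidation, Felkin–Anh at C5) to give the acyclic 4,5-epoxide F3. Ring-closing metathesis of F3 between its vinyl and 2-methylallyl ends (second-generation Hoveyda–Grubbs catalyst, dilute toluene) should close C1=C10, expected as the ring-cis macrocycle F4. The conditions of step 11 then give the ring-cis lactone F5, and because step 12 resets the C1=C10 geometry, its conditions take F5 to 23, where the route is rejoined.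

2. Step 3. Alkylation of the alkenylcopper may fail through protonation, attack at the acetate carbonyl, or loss of olefin geometry through the allenoate on warming. The fallback sets out from 4: the same cuprate adduct is quenched with iodine at −78 °C to give the α-iodo dienoate F6. Stille coupling with (tributylstannyl)methanol (Pd(PPh3)4, CuI) gives the hydroxymethyl dienoate F7, and acetylation (Ac2O, pyridine) returns to 8.

3. Step 12. Selenium dioxide may attack the C9 or C2 methylene instead of the C14 methyl, or the acid-sensitive oxirane may open transannularly. The fallback sets out from 22 and brings in oxygen by an ene reaction followed by allylic transposition. Photooxygenation (O2, tetraphenylporphyrin, visible light) should give the C1 hydroperoxide with an exocyclic C10=C14 methylene F8. PPh3 reduces it to the allylic alcohol F9, and catalytic Ph3SiOReO3 moves the hydroxyl to C14 and the olefin back to C1=C10, returning to 23.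

**Further compounds**

F1 | step 10 | methyl (2Z,4S)-2-(acetoxymethyl)-3-[(1R)-1-(tert-butyldimethylsilyloxy)-2-oxoethyl]-6-methyl-4-(3-methylbutanoyloxy)hepta-2,6-dienoate | COC(=O)/C(COC(C)=O)=C(/[C@@H](OC(=O)CC(C)C)CC(C)=C)[C@@H](O[Si](C)(C)C(C)(C)C)C=O
F2 | step 10 | diphenyl(hex-5-en-2-yl)sulfonium tetrafluoroborate | C=CCCC(C)[S+](c1ccccc1)c1ccccc1.F[B-](F)(F)F
F3 | step 10 | acyclic 4,5-epoxide (germacrane 4R,5R,6R,8S; C1 vinyl and C10 2-methylallyl ends) | COC(=O)/C(COC(C)=O)=C(/[C@@H](OC(=O)CC(C)C)CC(C)=C)[C@@H](O[Si](C)(C)C(C)(C)C)[C@H]1O[C@]1(C)CCC=C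
F4 | step 10 | ring-cis (C9/C2 cis at C1=C10) isomer of 20 | COC(=O)/C(COC(C)=O)=C1/[C@@H](OC(=O)CC(C)C)C/C(C)=C\CC[C@@]2(C)O[C@@H]2[C@@H]1O[Si](C)(C)C(C)(C)C
F5 | step 10 | ring-cis (C9/C2 cis at C1=C10) isomer of 22 | CC(=O)OCC1=C2[C@@H](OC(=O)CC(C)C)C/C(C)=C\CC[C@@]3(C)O[C@@H]3[C@@H]2OC1=O
F6 | step 3 | methyl (2E)-2-iodo-3-[(1R)-1-(tert-butyldimethylsilyloxy)-2,2-dimethoxyethyl]penta-2,4-dienoate | COC(=O)/C(I)=C(/C=C)[C@@H](O[Si](C)(C)C(C)(C)C)C(OC)OC
F7 | step 3 | methyl (2Z)-2-(hydroxymethyl)-3-[(1R)-1-(tert-butyldimethylsilyloxy)-2,2-dimethoxyethyl]penta-2,4-dienoate | COC(=O)/C(CO)=C(/C=C)[C@@H](O[Si](C)(C)C(C)(C)C)C(OC)OC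
F8 | step 12 | 1-hydroperoxy-10(14)-ene from 22 (C1 epimers) | CC(=O)OCC1=C2[C@@H](OC(=O)CC(C)C)CC(=C)C(OO)CC[C@@]3(C)O[C@@H]3[C@@H]2OC1=O
F9 | step 12 | 1-hydroxy-10(14)-ene from 22 (C1 epimers) | CC(=O)OCC1=C2[C@@H](OC(=O)CC(C)C)CC(=C)C(O)CC[C@@]3(C)O[C@@H]3[C@@H]2OC1=O
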